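Which of eta and alpha ends with the longer chains is a question of two entries in a ledger: the monomer in chains, and the chains begun that share it.

| flask | free monomer | initiator | remark | time |
|---|---|---|---|---|
| Friday's | 0.055 M | 4 mM | run made earlier |  |
| Thursday's | 0.10 M | 4 mM | run made earlier |  |
| Wednesday's | 0.23 M | 4 mM | run made earlier |  |
| eta | 0.20 M | 4.0 mM |  | 12 min |
| alpha | 0.050 M | 4.0 mM |  | 12 min |

| run | time / min | monomer in chains / % | free monomer / % |
|---|---|---|---|
| Friday's | 0.667 | 1 | 97 |
| Friday's | 1.50 | 0 | 100 |
| Friday's | 4.00 | 16 | 83 |
| Friday's | 8.00 | 32 | 65 |
| Thursday's | 1.00 | 0 | 98 |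
| Thursday's | 3.00 | 17 | 81 |
| Thursday's | 5.00 | 30 | 68 |
| Thursday's | 8.00 | 56 | 46 |
| Wednesday's | 2.00 | 20 | 79 |
| Wednesday's | 4.00 | 44 | 54 |
| Wednesday's | 6.00 | 68 | 37 |
| Wednesday's | 8.00 | 80 | 20 |

(standard deviation of a reading: 2 percentage points)

1. which of the two ends with the longer chains by the average number of monomer units in a chain (chains begun, living or dead) ("neither" if they lie within 10%) (eta / alpha / neither)
2. average number of monomer units in a chain (chains begun, living or dead) at the end, eta
3. average number of monomer units in a chain (chains begun, living or dead) at the end, alpha

- the average divides the monomer in chains by the number of chains begun, living and dead together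
- the earlier runs do not show the number of chains; that part of a forecast is a guess

I keep the free monomer's books first. Wednesday's last readings add up to 100%, each with a scatter of 2 percentage points, so I book each unit charged as still free or in a chain, and the first entry can be read. The second entry belongs to the initiator: of the 4.0 mM charged in each run, some part begins chains, and no reading shows how much. But the free monomer falls pseudo-first-order after a lag, with a slope of 0.229 min⁻¹ in Wednesday's run and 0.0611 min⁻¹ in Friday's, and Wednesday's line puts the lag at 0.970 min. If every growing chain takes up free monomer alike, the slope counts the growing chains, and the turnovers per chain go as monomer in chains divided by slope. That gives no absolute length, but it does give a ratio between flasks.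

Wednesday's slope is 3.75 times Friday's for a charge 4.18 times as large, so I scale each slope by its charge, giving 0.199 min⁻¹ for eta and 0.0556 min⁻¹ for alpha. For 12 min, less Wednesday's lag, I reckon eta at 88.9% reacted and alpha at 45.8%. The chain ratio, eta's monomer in chains over its slope divided by alpha's, is 2.17, so I commit to eta, longer by more than the margin of 10%.

The forecast also names eta, but with 90 and 30 monomer units, a ratio of 3.00, on the ground that “This suggests fewer active chains at low monomer”. The flask gives eta, at 257 against 106 monomer units, a ratio of 2.42 against my 2.17.

    free monomer + initiator → living end + monomer in chains (k = 0.538 M⁻¹ min⁻¹)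
    free monomer + living end → monomer in chains + living end, rate k2*[living end]*[free monomer] (k = 333 M⁻¹ min⁻¹)
    2 initiator → spent initiator (k = 111 M⁻¹ min⁻¹)
    2 free monomer → self-condensation product (k = 4.08 × 10⁻⁴ M⁻¹ min⁻¹)

In alpha the turning of free monomer into monomer in chains has 12% of its turnover up to 12 min behind it at 2.40 min, and at 6.00 min the initiator is down to 14.6% of its charge, with spent initiator at 0.00161 M and the living end at 2.02 × 10⁻⁴ M. The living end in alpha then stands at 2.44 × 10⁻⁴ M at 12.0 min, and monomer in chains has reached 51.8% of the free monomer charged. Read at 8.0 min instead, with alpha's slope kept, the same rule gives 32.3% reacted and, scaling alpha's length by the part reacted, 74.8 monomer units, and that neighbour of alpha stands at 77.1.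

All runs are calculated from invented constants.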